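## Retrosynthetic overview

1. The C4=C5 alkene of the target comes from a C4 carboxylic acid by dehydrodecarboxylation, so an acrylate ester serves as an acetylene equivalent.
2. The trans C1–OH / C2–OAc pair comes from a C1=C2 alkene by anti-epoxidation and hydrolysis with inversion at C1, assisted by the C6 benzoate.
3. The only ring, the cyclohexene, is closed by a catalytic enantioselective [4+2] cycloaddition that makes C3–C4 and C5–C6 together: a dienyl ester (C6=C1–C2=C3, carrying O6, C7 and O3) plus benzyl acrylate (C4, C5).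
4. Enabling feature: in the target ring the alkene C4=C5 is flanked by two cis, oxygen-bearing sp3 carbons C3 and C6, which are joined on the other side by the two-carbon unit C1–C2. The ring is therefore a 1,4-dioxygenated buta-1,3-diene plus a two-carbon dienophile.
5. The diene comes from 1,3-dihydroxyacetone (C6, C1, C7), a formyl ylide (C2, C3) and benzoyl chloride.

Key step: step 4

Remarks on the chemistry:
- Locants C1–C7 in the text are those of the target: C1 = C(OH)(CH2OBz), C2 and C3 = CH–OAc, C4=C5 = alkene, C6 = CH–OBz, C7 = CH2OBz. Systematic names of intermediates carry their own numbering.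
- Assumption: the (S)-configured oxazaborolidinium ion is taken to shield the acrylate face that leads to the adduct drawn. If the sense of induction is the opposite one, the (R)-catalyst is used and nothing else changes.
- 1,3-Dihydroxyacetone is drawn as the monomer; the commercial dimer dissociates in pyridine.

## Route

Step 1
Reactants: 1 1,3-dihydroxyacetone
Product: 2 2-oxopropane-1,3-diyl dibenzoate
Conditions: BzCl (2.2 equiv), pyridine, CH2Cl2, 0 °C → rt
Reagents that add atoms: benzoyl chloride, O=C(Cl)c1ccccc1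
Why: O-acylation (Schotten–Baumann type) of the two primary hydroxyls of the ketone monomer; no stereocentre is formed.

Step 2
Reactants: 2 2-oxopropane-1,3-diyl dibenzoate; 3 (triphenylphosphoranylidene)acetaldehyde
Product: 4 2-(2-oxoethylidene)propane-1,3-diyl dibenzoate
Conditions: toluene, 80 °C
Reagents that add atoms: none
Why: Wittig olefination of the activated, electron-poor ketone by the stabilised formyl ylide should give the enal, whose new double bond carries two identical CH2OBz groups, so no alkene geometry arises.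

Step 3
Reactants: 4 2-(2-oxoethylidene)propane-1,3-diyl dibenzoate
Product: 5 (1Z,3E)-2-[(benzoyloxy)methyl]-4-[(triisopropylsilyl)oxy]buta-1,3-dien-1-yl benzoate
Conditions: TIPSOTf, Et3N, CH2Cl2, −20 °C → rt
Reagents that add atoms: triisopropylsilyl trifluoromethanesulfonate, CC(C)[Si](OS(=O)(=O)C(F)(F)F)(C(C)C)C(C)C
Why: Soft enolisation of an enal to a 1-silyloxy-1,3-diene (O-silylation, then γ-deprotonation by Et3N); the (3E)-silyl enol ether follows from the s-trans enal, and the (1Z)-enol benzoate (benzoate trans to the vinyl group) should be favoured because it avoids A(1,3) strain in the planar diene, while the minor (1E) isomer cannot reach the reactive s-cis form in step 4.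

Step 4
Reactants: 5 (1Z,3E)-2-[(benzoyloxy)methyl]-4-[(triisopropylsilyl)oxy]buta-1,3-dien-1-yl benzoate; 6 benzyl acrylate
Product: 7 benzyl (1R,2S,5S)-5-(benzoyloxy)-4-[(benzoyloxy)methyl]-2-[(triisopropylsilyl)oxy]cyclohex-3-ene-1-carboxylate (ester, silyloxy and benzoyloxy groups all cis)
Conditions: (S)-3,3-diphenyl-1-(2-methylphenyl)tetrahydro-1H,3H-pyrrolo[1,2-c][1,3,2]oxazaborole (20 mol %), (CF3SO2)2NH (18 mol %), CH2Cl2, −78 → −40 °C, diene and acrylate in equimolar amounts
Reagents that add atoms: none
Why: The acrylate, bound through its carbonyl oxygen to the cationic boron of the oxazaborolidinium ion, undergoes a concerted but asynchronous, suprafacial [4+2] cycloaddition with the s-cis diene, the closest known reaction type being the oxazaborolidinium-catalysed enantioselective Diels–Alder reaction of acrylate esters with silyloxy-substituted acyclic dienes. The one ring of the target, the cyclohexene, is closed by this intermolecular cycloaddition, which forms C3–C4 and C5–C6 in the same event (C5–C6 leading). C3 and C6 become cis because both oxygens are outside substituents of the (1Z,3E)-diene, C4 becomes cis to the C3 silyloxy group through the endo orientation of the ester, and the absolute configuration of all three centres follows from the catalyst, which shields one face of the bound acrylate. Because C4 is erased later, regio-, endo- and facial selectivity must all be high, since the wrong regioisomer or the exo adduct would end as the enantiomer of the target. Regiochemistry is secured in the substrate: the silyl enol ether oxygen at C3 and the C7 branch at C1 place the largest HOMO coefficient on C6, which bonds to the acrylate β-carbon, whereas the enol benzoate oxygen at C6 is only a weak donor. The steric bulk of the triisopropylsilyl group and the low temperature should keep the dienol ether intact.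

Step 5
Reactants: 7 benzyl (1R,2S,5S)-5-(benzoyloxy)-4-[(benzoyloxy)methyl]-2-[(triisopropylsilyl)oxy]cyclohex-3-ene-1-carboxylate
Product: 8 anti-epoxide of 7: benzyl 5-(benzoyloxy)-4-[(benzoyloxy)methyl]-3,4-epoxy-2-[(triisopropylsilyl)oxy]cyclohexane-1-carboxylate, oxirane oxygen on the ring face opposite to the ester, silyloxy and benzoyloxy groups
Conditions: mCPBA, CH2Cl2, 0 °C → rt
Reagents that add atoms: 3-chloroperoxybenzoic acid (mCPBA), OOC(=O)c1cccc(Cl)c1
Why: Prilezhaev epoxidation of the trisubstituted C1=C2 alkene; the peracid should approach the face opposite to the three cis substituents at C3, C4 and C6, which sets C1 and C2 as the anti-epoxide.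

Step 6
Reactants: 8 anti-epoxide of 7
Product: 9 benzyl (1R,2R,3S,4R,5S)-5-(benzoyloxy)-4-[(benzoyloxy)methyl]-3,4-dihydroxy-2-[(triisopropylsilyl)oxy]cyclohexane-1-carboxylate
Conditions: HClO4 (aq., 10 mol %), THF–H2O (4:1), rt → 40 °C
Reagents that add atoms: water, O
Why: Acid-catalysed epoxide hydrolysis with neighbouring-group participation: C–O cleavage should occur at the tertiary carbon C1 with inversion, assisted by the trans-disposed C6 benzoate carbonyl, while C2 keeps the epoxide oxygen, so C1–OH ends cis to C6–OBz and C2–OH trans to both of its neighbours.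

Step 7
Reactants: 9 benzyl (1R,2R,3S,4R,5S)-5-(benzoyloxy)-4-[(benzoyloxy)methyl]-3,4-dihydroxy-2-[(triisopropylsilyl)oxy]cyclohexane-1-carboxylate
Product: 10 benzyl (1R,2R,3S,4R,5S)-5-(benzoyloxy)-4-[(benzoyloxy)methyl]-2,3,4-trihydroxycyclohexane-1-carboxylate
Conditions: HF·pyridine, THF–pyridine, 0 °C → rt
Reagents that add atoms: none
Why: Fluoride-mediated Si–O cleavage under mildly acidic conditions should remove the silyl ether without acyl migration or retro-aldol opening of the β-hydroxy ester; no stereocentre is touched.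

Step 8
Reactants: 10 benzyl (1R,2R,3S,4R,5S)-5-(benzoyloxy)-4-[(benzoyloxy)methyl]-2,3,4-trihydroxycyclohexane-1-carboxylate
Product: 11 benzyl (1R,2R,3S,4S,5S)-2,3-bis(acetyloxy)-5-(benzoyloxy)-4-[(benzoyloxy)methyl]-4-hydroxycyclohexane-1-carboxylate
Conditions: Ac2O (2.5 equiv), pyridine, 4-(dimethylamino)pyridine (cat.), CH2Cl2, 0 °C
Reagents that add atoms: acetic anhydride, CC(=O)OC(C)=O
Why: Nucleophile-catalysed acetylation should take the two secondary hydroxyls at C2 and C3 and leave the hindered tertiary C1–OH free (steric selectivity).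

Step 9
Reactants: 11 benzyl (1R,2R,3S,4S,5S)-2,3-bis(acetyloxy)-5-(benzoyloxy)-4-[(benzoyloxy)methyl]-4-hydroxycyclohexane-1-carboxylate
Product: 12 (1R,2R,3S,4S,5S)-2,3-bis(acetyloxy)-5-(benzoyloxy)-4-[(benzoyloxy)methyl]-4-hydroxycyclohexane-1-carboxylic acid
Conditions: H2 (1 atm), Pd/C (10 % Pd), EtOAc, rt
Reagents that add atoms: none
Why: Hydrogenolysis of the benzyl ester gives the free acid; benzoates, acetates and the tertiary alcohol are inert and no alkene is present at this stage.

Step 10
Reactants: 12 (1R,2R,3S,4S,5S)-2,3-bis(acetyloxy)-5-(benzoyloxy)-4-[(benzoyloxy)methyl]-4-hydroxycyclohexane-1-carboxylic acid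
Product: 13 [(1S,2S,3R,6S)-2,3-bis(acetyloxy)-6-(benzoyloxy)-1-hydroxycyclohex-4-en-1-yl]methyl benzoate
Conditions: 9-(2-chlorophenyl)acridine (10 mol %), Co(dmgH)2(py)Cl [chloro(pyridine)bis(dimethylglyoximato)cobalt] (5 mol %), CH2Cl2–MeCN (2:1), 400 nm LED, 25 °C
Reagents that add atoms: none
Why: Photocatalytic dehydrodecarboxylation of an aliphatic acid: proton-coupled electron transfer in the acridine–acid complex gives the C4 radical after loss of CO2, and the cobaloxime in its divalent cobalt state should remove a hydrogen atom from the unhindered C5 methylene and not from the tertiary, acetoxy-bearing C3–H, which installs C4=C5 and erases the auxiliary stereocentre.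

## Compound list

1 | 1,3-dihydroxyacetone (commercial as its dimer) | O=C(CO)CO | starting material
2 | 2-oxopropane-1,3-diyl dibenzoate | O=C(COC(=O)c1ccccc1)COC(=O)c1ccccc1 | intermediate
3 | (triphenylphosphoranylidene)acetaldehyde | O=CC=P(c1ccccc1)(c1ccccc1)c1ccccc1 | starting material
4 | 2-(2-oxoethylidene)propane-1,3-diyl dibenzoate | O=CC=C(COC(=O)c1ccccc1)COC(=O)c1ccccc1 | intermediate
5 | (1Z,3E)-2-[(benzoyloxy)methyl]-4-[(triisopropylsilyl)oxy]buta-1,3-dien-1-yl benzoate | CC(C)[Si](C(C)C)(C(C)C)O/C=C/C(COC(=O)c1ccccc1)=C/OC(=O)c1ccccc1 | intermediate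
6 | benzyl acrylate | C=CC(=O)OCc1ccccc1 | starting material
7 | benzyl (1R,2S,5S)-5-(benzoyloxy)-4-[(benzoyloxy)methyl]-2-[(triisopropylsilyl)oxy]cyclohex-3-ene-1-carboxylate | CC(C)[Si](C(C)C)(C(C)C)O[C@@H]1[C@H](C(=O)OCc2ccccc2)C[C@H](OC(=O)c2ccccc2)C(COC(=O)c2ccccc2)=C1 | intermediate
8 | anti-epoxide of 7 (oxirane trans to the ester, silyloxy and benzoyloxy groups) | CC(C)[Si](C(C)C)(C(C)C)O[C@@H]1[C@H](C(=O)OCc2ccccc2)C[C@H](OC(=O)c2ccccc2)[C@@]3(COC(=O)c2ccccc2)O[C@@H]13 | intermediate
9 | benzyl (1R,2R,3S,4R,5S)-5-(benzoyloxy)-4-[(benzoyloxy)methyl]-3,4-dihydroxy-2-[(triisopropylsilyl)oxy]cyclohexane-1-carboxylate | CC(C)[Si](C(C)C)(C(C)C)O[C@@H]1[C@H](C(=O)OCc2ccccc2)C[C@H](OC(=O)c2ccccc2)[C@@](O)(COC(=O)c2ccccc2)[C@H]1O | intermediate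
10 | benzyl (1R,2R,3S,4R,5S)-5-(benzoyloxy)-4-[(benzoyloxy)methyl]-2,3,4-trihydroxycyclohexane-1-carboxylate | O[C@@H]1[C@H](C(=O)OCc2ccccc2)C[C@H](OC(=O)c2ccccc2)[C@@](O)(COC(=O)c2ccccc2)[C@H]1O | intermediate
11 | benzyl (1R,2R,3S,4S,5S)-2,3-bis(acetyloxy)-5-(benzoyloxy)-4-[(benzoyloxy)methyl]-4-hydroxycyclohexane-1-carboxylate | CC(=O)O[C@@H]1[C@H](C(=O)OCc2ccccc2)C[C@H](OC(=O)c2ccccc2)[C@@](O)(COC(=O)c2ccccc2)[C@H]1OC(C)=O | intermediate
12 | (1R,2R,3S,4S,5S)-2,3-bis(acetyloxy)-5-(benzoyloxy)-4-[(benzoyloxy)methyl]-4-hydroxycyclohexane-1-carboxylic acid | CC(=O)O[C@@H]1[C@H](C(O)=O)C[C@H](OC(=O)c2ccccc2)[C@@](O)(COC(=O)c2ccccc2)[C@H]1OC(C)=O | intermediate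
13 | [(1S,2S,3R,6S)-2,3-bis(acetyloxy)-6-(benzoyloxy)-1-hydroxycyclohex-4-en-1-yl]methyl benzoate | CC(=O)O[C@@H]1C=C[C@H](OC(=O)c2ccccc2)[C@@](O)(COC(=O)c2ccccc2)[C@H]1OC(C)=O | target

## Step count and risks

Total step count: 10. Longest linear sequence: 10 steps (from 1,3-dihydroxyacetone).

The three steps most likely to fail:

**Step 4 (key cycloaddition).** The strongly acidic boron catalyst may transfer or strip the silyl group of the dienol ether. The reaction would then run through a stepwise Mukaiyama–Michael pathway with achiral silyl-cation catalysis, which would erode enantio-, endo- and regiocontrol; the minor diene isomer could also enter by that pathway. Fallback: setting out from diene 5, a chelating acrylate surrogate, 4-hydroxy-4-methylpent-1-en-3-one, is used under two-point binding to divalent copper (Cu(OTf)2 with (R,R)-2,2'-isopropylidenebis(4-tert-butyl-2-oxazoline), 10 mol %, CH2Cl2, −20 °C; the ligand enantiomer that gives the drawn adduct is chosen). This should give the hydroxy ketone adduct F1. Oxidative cleavage of the ketol with NaIO4 in MeOH–H2O gives the cyclohexenecarboxylic acid F2, and benzylation (BnBr, KHCO3, DMF) comes back to the route at 7.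

**Step 10 (dehydrodecarboxylation).** Hydrogen abstraction may occur toward the acetoxy-bearing carbon (enol acetate formation), the cobalt hydride may move the new double bond, or conversion may be poor in this crowded acid. Fallback: setting out from acid 12, esterification with N-hydroxypyridine-2-thione (N,N'-dicyclohexylcarbodiimide, CH2Cl2, 0 °C, dark) gives the thiohydroxamate (Barton) ester F6. Photolysis with PhSeSePh (tungsten lamp, CH2Cl2) gives the C4 phenyl selenide F7 as an epimer mixture. Oxidation with aqueous H2O2 and pyridine in CH2Cl2 gives the selenoxide F8, whose syn-elimination runs away from the acetoxy-bearing carbon and comes back to the route at 13.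

**Step 6 (epoxide hydrolysis).** The ring may open at the secondary carbon C2 (by water or by the C4 ester carbonyl, with lactonisation), a hydride shift may give a ketone, or the benzoyl group may migrate. Fallback: setting out from adduct 7, the silyl ether is removed first (HF·pyridine, THF) to give the allylic alcohol F3. Hydroxyl-directed epoxidation (VO(acac)2, t-BuOOH, CH2Cl2) gives the syn-epoxy alcohol F4, with the oxirane on the same face as the C3 hydroxyl. SN2 opening at the secondary carbon C2 by acetate from the opposite face (CsOAc, AcOH, DMF, 80 °C) gives the monoacetate F5, with C2–OAc trans and C1–OH cis to the C6 benzoate. Acetylation of the remaining secondary hydroxyl (Ac2O, pyridine) comes back to the route at 11.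

## Further compounds

F1 | step 4 | 1-[(1R,2S,5S)-5-(benzoyloxy)-4-[(benzoyloxy)methyl]-2-[(triisopropylsilyl)oxy]cyclohex-3-en-1-yl]-2-hydroxy-2-methylpropan-1-one (hydroxy ketone adduct) | CC(C)[Si](C(C)C)(C(C)C)O[C@@H]1[C@H](C(=O)C(C)(C)O)C[C@H](OC(=O)c2ccccc2)C(COC(=O)c2ccccc2)=C1
F2 | step 4 | (1R,2S,5S)-5-(benzoyloxy)-4-[(benzoyloxy)methyl]-2-[(triisopropylsilyl)oxy]cyclohex-3-ene-1-carboxylic acid | CC(C)[Si](C(C)C)(C(C)C)O[C@@H]1[C@H](C(O)=O)C[C@H](OC(=O)c2ccccc2)C(COC(=O)c2ccccc2)=C1
F3 | step 6 | benzyl (1R,2S,5S)-5-(benzoyloxy)-4-[(benzoyloxy)methyl]-2-hydroxycyclohex-3-ene-1-carboxylate | O[C@@H]1[C@H](C(=O)OCc2ccccc2)C[C@H](OC(=O)c2ccccc2)C(COC(=O)c2ccccc2)=C1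
F4 | step 6 | syn-epoxy alcohol: benzyl 5-(benzoyloxy)-4-[(benzoyloxy)methyl]-3,4-epoxy-2-hydroxycyclohexane-1-carboxylate, oxirane cis to the hydroxyl, ester and benzoyloxy groups | O[C@@H]1[C@H](C(=O)OCc2ccccc2)C[C@H](OC(=O)c2ccccc2)[C@]3(COC(=O)c2ccccc2)O[C@H]13
F5 | step 6 | benzyl (1R,2R,3S,4S,5S)-3-(acetyloxy)-5-(benzoyloxy)-4-[(benzoyloxy)methyl]-2,4-dihydroxycyclohexane-1-carboxylate | O[C@@H]1[C@H](C(=O)OCc2ccccc2)C[C@H](OC(=O)c2ccccc2)[C@@](O)(COC(=O)c2ccccc2)[C@H]1OC(C)=O
F6 | step 10 | 2-thioxopyridin-1(2H)-yl ester of acid 12 (Barton ester) | CC(=O)O[C@@H]1[C@H](C(=O)On2ccccc2=S)C[C@H](OC(=O)c2ccccc2)[C@@](O)(COC(=O)c2ccccc2)[C@H]1OC(C)=O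
F7 | step 10 | C4 phenyl selenide (epimer mixture at the selenium-bearing carbon): [(1S,2S,3S,6S)-2,3-bis(acetyloxy)-6-(benzoyloxy)-1-hydroxy-4-(phenylselanyl)cyclohexyl]methyl benzoate | CC(=O)O[C@@H]1C([Se]c2ccccc2)C[C@H](OC(=O)c2ccccc2)[C@@](O)(COC(=O)c2ccccc2)[C@H]1OC(C)=O
F8 | step 10 | selenoxide of F7 (mixture at selenium and at the selenium-bearing carbon) | CC(=O)O[C@@H]1C([Se](=O)c2ccccc2)C[C@H](OC(=O)c2ccccc2)[C@@](O)(COC(=O)c2ccccc2)[C@H]1OC(C)=O
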